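## Structural features

The target is a germacranolide. A ten-membered carbocycle (C1–C10) is fused at C6–C7 to an α,β-unsaturated γ-lactone (O–C6, C7=C11, C12=O), and the lactone α-carbon C11 carries the acetoxymethyl group C13. The carbocycle holds a Z trisubstituted alkene C4=C5 (methyl C15 on C4) flanked by two allylic oxygen stereocentres, C3 (acetate, S) and C6 (lactone oxygen, R). It also holds an exocyclic methylene C10=C14 next to the third stereocentre, C1 (hydroperoxide, R). No two stereocentres are adjacent: C1 and C3 are 1,3-related across C2, and C3 and C6 are 1,4-related across the Z-alkene, so each centre needs its own source of control. The fragile groups are: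

- the secondary allylic hydroperoxide (reduced by phosphines and low-valent metals, fragmented by base);
- the two acetates, of which the C3 one is allylic and would ionise with zerovalent palladium;
- C6–H, which is the γ-hydrogen of the butenolide and also allylic, so base can epimerise it;
- the butenolide as a Michael acceptor.

The real difficulty is twofold: closing a strained ten-membered ring that contains a Z-alkene, and handling five oxygen functions so that the hydroperoxide is the last group made. The key step uses the C8–C9 bond. C9 is one of two equivalent CH2 termini of the allyl unit C9–C10(=C14), and C8 is α to C7, which can be a ketone as long as the butenolide is not yet built. An enolate at C8 and an allyl cation over C9–C10–C14 are therefore natural partners.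

## Logic of the disconnections

**38 ⇒ 37 ⇒ 33 + 35.** The O–C bond of the peroxyketal and then the C1–O bond are cut. A hydroperoxide tolerates neither phosphines, low-valent metals, hydrides nor acylating agents, so it must be made last; cutting C1–O turns it into a secondary alcohol that earlier steps can carry protected. The forward step is an SN2 displacement at an allylic secondary carbon. It therefore demands the opposite (S) configuration at C1 in all earlier compounds, and a mono-protected hydrogen peroxide (35, from 34) so that only one O–C bond forms.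

**33 ⇒ 32 ⇒ 31 ⇒ 30 ⇒ 29.** Only O–acyl, O–Si and O–benzyl bonds are cut. The acetates cannot be present while zerovalent palladium or carbanion bases are in use. They are traced back to a 4-methoxybenzyl ether at C13 and a tert-butyldimethylsilyl ether at C3, and the C1 oxygen to a triisopropylsilyl ether that outlives both. This costs four protecting-group steps and requires three levels of lability.

**29 ⇒ 28 ⇒ 23 + 27.** The C7=C11 double bond and the C12–O(C6) ester bond are cut. This removes the butenolide with C11–C13 in one move and leaves an α-hydroxy ketone. The forward step is an intramolecular Horner–Wadsworth–Emmons olefination. It is preferred to an ester-enolate aldol closure because the phosphonate is by far the most acidic site of 28, so an amine base suffices and C6–H next to the ketone is spared. It demands a phosphonoacetic acid that already carries the C13 oxygen (27, from 24 and 25).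

**23 ⇒ 22 ⇒ 21 (key).** The C8–C9 bond is cut and the two carbons are reconnected through a CO2 unit. The ten-membered carbocycle becomes a twelve-membered lactone in which C9–O is an allylic ester and C8 lies between two carbonyls. The gain is that the hard C–C ring closure is replaced by an ester-forming one, and that C8 and C9 are held 1,4 to each other before they bond. The forward step demands an enolate at C8 only, a symmetrical allyl unit and no second allylic ester, hence ethers at C1, C3 and C6.

**21 ⇒ 19 (through 20) ⇒ 18 ⇒ 16 + 17.** The lactone C–O bond is cut to a hydroxy β-keto ester, and the C7–C8 bond to an aldehyde and a diazoacetate. A tert-butyl ester is chosen because it releases the acylketene at the boiling point of toluene, which an ethyl ester does not. The carbon that is homologated is the aldehyde carbon C7, so C6 must enter already oxygenated and configured. The C9 hydroxyl needs a group removable beside three silyl ethers and a β-keto ester, which is why the 4-methoxybenzyl ether is placed there and not at C1.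

**16 ⇒ 15 ⇒ 14 ⇒ 13.** Functional-group changes only: the α-silyloxy aldehyde goes back to a terminal acetonide. This keeps C6/C7 inert during aldol and reduction, and later demands a chemoselective oxidation of a primary silyl ether.

**13 ⇒ 12 ⇒ 11 ⇒ 10 ⇒ 5 + 8.** The C3–H bond (reduction) and the C1–C2 bond (aldol) are cut. The chain splits into two pieces of similar size at the one place where both new stereocentres can be set by reagents; C6 is too remote to help or interfere. The C1 hydroxyl of 10 is β to a ketone and allylic, so it is silylated at low temperature rather than benzylated under acid.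

**5 ⇒ 3 ⇒ 1 + 2, and 8 ⇒ 7 ⇒ 6.** The C4=C5 bond is cut by a Z-selective olefination. C5, C6, C7 and the C6 configuration come from the chiral pool; C3, C4 and C15 come from the phosphonate. A four-carbon C15–C4–C5–C6 unit would stop short of C7 and bring no stereocentre. The enal comes from the symmetrical diol 6 by mono-protection and oxidation.

## Other disconnections considered

**Alternative 1:** The cut removes C6–C7, C11–C12 and C12–O together and leads to the open-chain alkynyl Z-enal A2. In the forward step Ru3(CO)12 under CO (or Mo(CO)6) would couple alkyne, aldehyde and CO in a hetero-Pauson–Khand-type cyclocarbonylation to the dienolide A1. A Schenck ene reaction with singlet oxygen would then give the target.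

- In its favour: three bonds and both rings form in one step, the acetates are present from the start, C1 needs no protecting group, and the hydroperoxide arises by an addition that is known for germacrene-type alkenes. On step economy and on the way the hydroperoxide is made it is better than the chosen plan.
- Against it: this cyclocarbonylation is established where a short tether forces alkyne and aldehyde onto one metal and a five- or six-membered ring results. For a ten-membered ring nothing holds the ends together, so oligomerisation is the likely course. The conjugated Z-enal is a poor and isomerisable aldehyde partner. C6 would be created in this step under remote control from C3 only. The propargylic and allylic acetates would face a low-valent metal carbonyl at high temperature.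
- Comparison: on structure it is the more convergent plan. On mechanism the chosen plan is safer, because C8 and C9 are pre-organised in a lactone and C6 comes from the chiral pool.

**Alternative 2:** The cut removes the C6–O and C3–O bonds and leads to the ring-diene carboxylic acid A4. In the forward step Pd(OAc)2, benzoquinone and LiOAc in chloride-free acetic acid would let the carboxylate attack C6 of the diene bound to divalent palladium, and would deliver acetate to C3 of the resulting allyl, giving A3.

- In its favour: two C–O bonds, two stereocentres and the Z-alkene are set in one catalytic oxidation. The C3 oxygen arrives directly as the acetate, so no protecting-group exchange is needed, which is better than the chosen plan. The C3/C6 relationship follows from the mechanism (attack anti to the metal, then delivery from the metal) rather than from two separate reagent-controlled steps.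
- Against it: A4 already contains the ten-membered ring, so ring formation is only moved earlier, onto a substrate with a 1,3-diene and an exocyclic alkylidene acid. The diene is unsymmetrical and must coordinate s-cis inside a medium ring. The absolute sense relative to C1 rests on a remote silyloxy group. Divalent palladium may also oxidise the allylic positions next to C10=C14.
- Comparison: A3 has the same (1S) oxygen as 32 and needs the same invertive peroxide installation, so the endgame is equal. Overall step economy would be no better once A4 has to be made.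

**Alternative 3:** The cut breaks C2–C3 and re-forms C5–C10, leading to the cis-dialkenylcyclohexanol A6. In the forward step KH with 18-crown-6 would trigger an anionic oxy-Cope rearrangement, and PhNTf2 would trap the ring-expanded enolate as the dienyl triflate A5.

- In its favour: this is the best-precedented entry to ten-membered 1,5-dienes. A chair transition state would translate the E-enol ether into the C3 configuration and the cis ring relationship into the Z C4=C5 and Z C1=C10 alkenes. No high dilution is needed and enolate formation makes it irreversible. On the reliability of ring formation it is better than the chosen key step.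
- Against it: A6 needs three contiguous stereocentres on a cyclohexane, a tertiary vinyl carbinol cis to the alkenyl group and a geometrically pure enol ether, which is a synthesis of its own. A5 would still need a methyl cross-coupling at C10, ketal removal, the same butenolide construction as here, and a substrate-controlled photooxygenation for C1.
- Comparison: the butenolide problem is equal in both plans. The extra functional-group changes make this route at least as long as the chosen one.

Key step: step 15

Remarks on the chemistry (assumptions):
- Germacrane locants (C1–C15) are used for all intermediates, and the descriptors (1S,3S,6R) refer to these locants.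
- (S)-Glyceraldehyde acetonide 1 is taken as purchasable and is distilled before use.
- (+)-Ipc2BCl is assumed to direct the methyl ketone enolate to the Si face of the aldehyde. The C1 configuration of 10 would be checked by Mosher ester analysis before going on.

## Route

Step 1
Reactants: 1 (S)-2,2-dimethyl-1,3-dioxolane-4-carbaldehyde; 2 ethyl 2-[bis(2,2,2-trifluoroethoxy)phosphoryl]propanoate
Product: 3 ethyl (2Z)-3-[(4R)-2,2-dimethyl-1,3-dioxolan-4-yl]-2-methylprop-2-enoate
Conditions: KN(SiMe3)2, 18-crown-6, THF, −78 °C
Reagents that add atoms: none
Why: Still–Gennari olefination: the electron-poor phosphonate under dissociating conditions eliminates from the kinetic adduct and should give the Z trisubstituted enoate (C3 cis to C6). The C6 stereocentre is carried over unchanged from 1.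

Step 2
Reactants: 3 ethyl (2Z)-3-[(4R)-2,2-dimethyl-1,3-dioxolan-4-yl]-2-methylprop-2-enoate
Product: 5 (3Z)-4-[(4R)-2,2-dimethyl-1,3-dioxolan-4-yl]-3-methylbut-3-en-2-one, via Weinreb amide 4 (not isolated)
Conditions: MeNHOMe·HCl, iPrMgCl, THF, −20 °C; then MeMgBr, 0 °C; aq. NH4Cl
Reagents that add atoms: methylmagnesium bromide, C[Mg]Br
Why: One-pot Weinreb ketone synthesis: the magnesium amide converts the ester into the N-methoxy-N-methylamide, whose chelated adduct with MeMgBr stops at the ketone. The Z geometry is not touched.

Step 3
Reactants: 6 2-methylenepropane-1,3-diol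
Product: 7 2-{[(4-methoxybenzyl)oxy]methyl}prop-2-en-1-ol
Conditions: NaH (1 equiv), PMBCl, Bu4NI (cat.), THF/DMF, 0 °C to rt (6 in excess)
Reagents that add atoms: 4-methoxybenzyl chloride, COc1ccc(CCl)cc1
Why: Williamson etherification; with the symmetrical diol in excess the mono-ether should dominate, and unreacted 6 is recovered.

Step 4
Reactants: 7 2-{[(4-methoxybenzyl)oxy]methyl}prop-2-en-1-ol
Product: 8 2-{[(4-methoxybenzyl)oxy]methyl}prop-2-enal
Conditions: MnO2, CH2Cl2, rt
Reagents that add atoms: none
Why: Selective oxidation of a primary allylic alcohol by MnO2; the enal is used at once because it polymerises on standing.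

Step 5
Reactants: 5 (3Z)-4-[(4R)-2,2-dimethyl-1,3-dioxolan-4-yl]-3-methylbut-3-en-2-one; 8 2-{[(4-methoxybenzyl)oxy]methyl}prop-2-enal
Product: 10 (1Z,5S)-1-[(4R)-2,2-dimethyl-1,3-dioxolan-4-yl]-5-hydroxy-6-{[(4-methoxybenzyl)oxy]methyl}-2-methylhepta-1,6-dien-3-one, via enol diisopinocampheylborinate 9 (not isolated)
Conditions: (+)-Ipc2BCl, Et3N, Et2O, 0 °C; then 8, −78 to −20 °C; then MeOH, pH 7 buffer, H2O2, 0 °C
Reagents that add atoms: none
Why: Boron aldol reaction of a methyl ketone through its Ipc2B enolate, forming C1–C2; the isopinocampheyl ligands should direct the enolate to the Si face of the aldehyde, which corresponds to the (1S) carbinol (reagent control, C6 is too remote to matter). The minor (1R) adduct is a diastereomer and is removed by chromatography.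

Step 6
Reactants: 10 (1S,6R) aldol adduct
Product: 11 C1 triisopropylsilyl ether of 10 [(1S,6R); C3 ketone]
Conditions: iPr3SiOTf, 2,6-lutidine, CH2Cl2, −78 °C
Reagents that add atoms: triisopropylsilyl trifluoromethanesulfonate, CC(C)[Si](C(C)C)(C(C)C)OS(=O)(=O)C(F)(F)F
Why: Silylation with a silyl triflate and a hindered base is fast at −78 °C, so the β-hydroxy ketone has no chance to eliminate or undergo retro-aldol cleavage.

Step 7
Reactants: 11 C1 triisopropylsilyl ether [(1S,6R); C3 ketone]
Product: 12 (1S,3S,6R) C3 allylic alcohol
Conditions: (R)-2-methyl-CBS-oxazaborolidine, catecholborane, toluene, −78 °C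
Reagents that add atoms: none
Why: Corey–Bakshi–Shibata reduction of an enone: with the alkenyl group as the large and C2H2 as the small substituent, the (R)-oxazaborolidine should deliver hydride to the face that gives the (3S) alcohol, 1,3-anti to C1, by reagent control. Catecholborane does not hydroborate C10=C14 at this temperature.

Step 8
Reactants: 12 (1S,3S,6R) C3 allylic alcohol
Product: 13 (1S,3S,6R) C3 tert-butyldimethylsilyl ether (C1 OTIPS, C6/C7 acetonide, C9 OPMB)
Conditions: tBuMe2SiOTf, 2,6-lutidine, CH2Cl2, −78 to 0 °C
Reagents that add atoms: tert-butyldimethylsilyl trifluoromethanesulfonate, CC(C)(C)[Si](C)(C)OS(=O)(=O)C(F)(F)F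
Why: Standard silylation of a hindered secondary allylic alcohol; the silyl ether will not ionise with zerovalent palladium later.

Step 9
Reactants: 13 (1S,3S,6R) acetonide
Product: 14 (1S,3S,6R) C6,C7-diol
Conditions: AcOH/H2O/THF (3:1:1), 40 °C
Reagents that add atoms: none
Why: Acid-catalysed hydrolysis of a terminal acetonide; secondary tert-butyldimethylsilyl and triisopropylsilyl ethers and the 4-methoxybenzyl ether should survive aqueous acetic acid. C3 is already a protected alcohol, so the Z-related C6 hydroxyl cannot close a furan.

Step 10
Reactants: 14 (1S,3S,6R) C6,C7-diol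
Product: 15 C6,C7-bis(triethylsilyl) ether
Conditions: Et3SiOTf, 2,6-lutidine, CH2Cl2, −78 °C
Reagents that add atoms: triethylsilyl trifluoromethanesulfonate, CC[Si](CC)(CC)OS(=O)(=O)C(F)(F)F
Why: Exhaustive silylation of the diol; the triethylsilyl group is chosen because its primary ether can be oxidised directly and its secondary ether can later be removed beside the bulkier silyl ethers.

Step 11
Reactants: 15 C6,C7-bis(triethylsilyl) ether
Product: 16 (1S,3S,6R) C7 aldehyde with C6 triethylsilyl ether
Conditions: (COCl)2, DMSO, CH2Cl2, −78 to −40 °C; then Et3N, −78 to 0 °C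
Reagents that add atoms: none
Why: Swern oxidation applied directly to a primary triethylsilyl ether: the chlorosulfonium ion attacks the unhindered primary ether oxygen, the silyl group leaves as the chloride, and the alkoxysulfonium ion collapses to the aldehyde. Secondary silyl ethers are too hindered to react, and the cold amine quench protects the C6 centre.

Step 12
Reactants: 16 C7 aldehyde; 17 tert-butyl diazoacetate
Product: 18 tert-butyl β-keto ester (C7 ketone, C8 methylene, C6 OTES, C9 OPMB)
Conditions: SnCl2 (0.2 equiv), CH2Cl2, rt
Reagents that add atoms: none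
Why: Roskamp reaction: the diazo carbon adds to the Lewis-acid-activated aldehyde and a 1,2-hydride shift with loss of N2 gives the β-keto ester, forming C7–C8. The conditions are neutral, so the α-silyloxy centre C6 should keep its configuration.

Step 13
Reactants: 18 tert-butyl β-keto ester
Product: 19 C9 primary allylic alcohol with the tert-butyl β-keto ester
Conditions: DDQ, CH2Cl2/pH 7 buffer, 0 °C
Reagents that add atoms: none
Why: Oxidative cleavage of the only 4-methoxybenzyl ether (hydride abstraction at the benzylic carbon, then hydrolysis); silyl ethers and the β-keto ester are inert under buffered conditions.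

Step 14
Reactants: 19 C9 alcohol with the tert-butyl β-keto ester
Product: 21 twelve-membered allyl β-keto lactone [(1S,3S,6R); C1 OTIPS; C3 OTBS; C6 OTES], via acylketene 20 (not isolated)
Conditions: toluene, 110 °C, 0.5 mM (slow addition)
Reagents that add atoms: none
Why: Acylketene macrolactonisation: the tert-butyl β-keto ester loses tert-butanol thermally, and the acylketene is trapped by the only free hydroxyl (C9) to close the twelve-membered ring. High dilution disfavours dimers, and no activating agent or base is present that could touch C6.

Step 15
Reactants: 21 twelve-membered allyl β-keto lactone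
Product: 22 ten-membered C7 ketone with C10 exocyclic methylene [(1S,3S,6R); C1 OTIPS; C3 OTBS; C6 OTES]
Conditions: Pd(PPh3)4 (10 mol %), THF, 40 °C, 1 mM (slow addition), degassed
Reagents that add atoms: none
Why: Zerovalent palladium adds oxidatively to the allylic C9–O bond of 21 and expels the β-keto carboxylate, which stays tied to the π-allyl unit over C9–C10–C14 through the C1–C7 chain; the carboxylate loses CO2, the enolate can only form on the C8 side of C7, and C-allylation at C8 closes the ring (if C8 is allylated before CO2 is lost, the β-keto acid so formed decarboxylates to the same ketone). The closest known reaction is the palladium-catalysed decarboxylative allylation of allyl β-keto esters, the catalysed counterpart of the Carroll rearrangement, here run inside a ring so that the ring contracts by two atoms. The ten-membered carbocycle is closed by attack of the enolate carbon on a terminal allyl carbon; the two atoms are 1,4-related in the lactone (C8–C–O–C9) before ionisation, so the closure has the topology of a [3,3] shift and does not rely on chance encounter of chain ends. No stereocentre is formed: C8 stays CH2, and C9 and C14 are both CH2, so attack at either allyl terminus gives the same constitution. The step needs C-allylation rather than O-allylation or protonation, which the soft palladium enolate in a neutral, aprotic, dilute medium should provide, with high dilution also suppressing transfer of allyl groups or protons between molecules. It needs C6 to keep its configuration, which is secured because the enolate is generated regiospecifically at C8 by decarboxylation and consumed before it can equilibrate towards C6. It needs a single ionisable site, which is why C1, C3 and C6 carry silyl ethers and not the acetates of the target. Loss of CO2 makes the contraction irreversible.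

Step 16
Reactants: 22 ten-membered C7 ketone
Product: 23 (1S,3S,6R) C6 α-hydroxy ketone (C1 OTIPS, C3 OTBS)
Conditions: HF·pyridine, pyridine, THF, 0 °C
Reagents that add atoms: none
Why: Selective desilylation: under buffered fluoride the triethylsilyl ether is cleaved much faster than the tert-butyldimethylsilyl and triisopropylsilyl ethers, and the weakly acidic medium leaves the α-hydroxy ketone untouched.

Step 17
Reactants: 24 ethyl 2-(diethoxyphosphoryl)prop-2-enoate; 25 (4-methoxyphenyl)methanol
Product: 26 ethyl 2-(diethoxyphosphoryl)-3-[(4-methoxybenzyl)oxy]propanoate (racemic)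
Conditions: KOtBu (5 mol %), THF, 0 °C to rt
Reagents that add atoms: none
Why: Base-catalysed oxa-Michael addition of an alkoxide to a doubly activated acrylate; the adduct carbanion is protonated by the alcohol, which carries the chain.

Step 18
Reactants: 26 ethyl 2-(diethoxyphosphoryl)-3-[(4-methoxybenzyl)oxy]propanoate
Product: 27 2-(diethoxyphosphoryl)-3-[(4-methoxybenzyl)oxy]propanoic acid (racemic)
Conditions: LiOH, THF/H2O, 0 °C; then aq. HCl to pH 2
Reagents that add atoms: lithium hydroxide, [Li+].[OH-]
Why: Saponification of the activated carboxylic ester, which is far faster than hydrolysis of the phosphonate esters; low temperature keeps loss of the β-alkoxy group from the small carbanion fraction slow.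

Step 19
Reactants: 23 C6 α-hydroxy ketone; 27 2-(diethoxyphosphoryl)-3-[(4-methoxybenzyl)oxy]propanoic acid
Product: 28 C6 ester of 23 with 27 (epimers at the phosphonate carbon C11)
Conditions: EDC·HCl, DMAP (cat.), CH2Cl2, 0 °C to rt
Reagents that add atoms: none
Why: Steglich-type carbodiimide esterification of the only free hydroxyl; the stereochemistry at the phosphonate carbon is irrelevant because it becomes sp2 in the next step.

Step 20
Reactants: 28 C6 phosphonoester
Product: 29 butenolide [(1S,3S,6R); C13 OPMB; C3 OTBS; C1 OTIPS]
Conditions: LiCl, iPr2NEt, MeCN, 0 °C to rt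
Reagents that add atoms: none
Why: Intramolecular Horner–Wadsworth–Emmons olefination under Masamune–Roush conditions: the lithium-chelated phosphonate is the only site an amine base can deprotonate, its carbanion attacks the C7 ketone in a five-membered mode, and loss of diethyl phosphate gives the C7=C11 butenolide. Loss of 4-methoxybenzyloxide from the carbanion only regenerates the phosphonoacrylate to which the alkoxide adds again, whereas olefination is irreversible; C6 is not deprotonated under these conditions.

Step 21
Reactants: 29 butenolide with C13 OPMB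
Product: 30 C13 primary alcohol (C3 OTBS, C1 OTIPS)
Conditions: DDQ, CH2Cl2/pH 7 buffer, 0 °C to rt
Reagents that add atoms: none
Why: Oxidative removal of the 4-methoxybenzyl ether; it is done while C3 is still silylated so that no free secondary allylic alcohol is exposed to the quinone.

Step 22
Reactants: 30 C13 alcohol
Product: 31 (1S,3S,6R) C3,C13-diol (C1 OTIPS)
Conditions: HF·pyridine, pyridine, THF, 0 °C to rt
Reagents that add atoms: none
Why: Fluoride-mediated desilylation under acidic, non-basic conditions, which spare C6–H; the bulkier triisopropylsilyl ether at C1 is cleaved much more slowly than the tert-butyldimethylsilyl ether at C3.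

Step 23
Reactants: 31 C3,C13-diol
Product: 32 (1S,3S,6R) C3,C13-diacetate (C1 OTIPS)
Conditions: Ac2O, pyridine, DMAP (cat.), CH2Cl2, 0 °C
Reagents that add atoms: acetic anhydride, CC(=O)OC(C)=O
Why: Nucleophile-catalysed acetylation of a primary and a secondary allylic alcohol; pyridine is too weak a base to epimerise C6.

Step 24
Reactants: 32 C3,C13-diacetate with C1 OTIPS
Product: 33 (1S,3S,6R) C1 alcohol diacetate
Conditions: HF·pyridine (excess), THF, rt
Reagents that add atoms: none
Why: Unbuffered HF·pyridine removes the remaining secondary triisopropylsilyl ether; acetates and the butenolide are stable, and the acidic medium avoids migration of the C3 acetate to the 1,3-related C1 hydroxyl.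

Step 25
Reactants: 34 2,3-dimethylbut-2-ene
Product: 35 2-methoxypropan-2-yl hydroperoxide
Conditions: O3, MeOH/CH2Cl2, −78 °C; then N2 purge (kept in solution)
Reagents that add atoms: ozone, [O-][O+]=O; methanol, CO
Why: Ozonolysis in methanol: the Criegee carbonyl oxide from the tetrasubstituted alkene is trapped by the solvent to give the α-methoxy hydroperoxide, a mono-protected hydrogen peroxide.

Step 26
Reactants: 33 (1S) C1 alcohol diacetate; 35 2-methoxypropan-2-yl hydroperoxide
Product: 37 (1R,3S,6R) C1 (2-methoxypropan-2-yl)peroxy diacetate, via C1 mesylate 36 (not isolated)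
Conditions: (MeSO2)2O, iPr2NEt, CH2Cl2, −20 °C; then 35, CsOH·H2O, DMF, 0 °C
Reagents that add atoms: none
Why: Sulfonylation, then SN2 displacement by a peroxide anion: the caesium salt of 35 is a weakly basic α-effect oxygen nucleophile that attacks the allylic mesylate from the back and inverts C1 from S to R. The anhydride avoids chloride, which would give an allylic chloride, and the ketal end of 35 prevents a second alkylation.

Step 27
Reactants: 37 C1 (2-methoxypropan-2-yl)peroxy diacetate
Product: 38 target, (1R,3S,6R)-3,13-diacetoxy-1-hydroperoxygermacra-4Z,7(11),10(14)-trien-12,6-olide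
Conditions: AcOH/H2O/THF (4:1:1), rt
Reagents that add atoms: none
Why: Mild acid hydrolysis of the peroxyketal releases the hydroperoxide with acetone and methanol; the O–O bond, the acetates and the C1 configuration are not affected.

## Compound list

1 | (S)-2,2-dimethyl-1,3-dioxolane-4-carbaldehyde | O=C[C@@H]1COC(C)(C)O1 | starting material
2 | ethyl 2-[bis(2,2,2-trifluoroethoxy)phosphoryl]propanoate | CCOC(=O)C(C)P(=O)(OCC(F)(F)F)OCC(F)(F)F | starting material
3 | ethyl (2Z)-3-[(4R)-2,2-dimethyl-1,3-dioxolan-4-yl]-2-methylprop-2-enoate | CCOC(=O)/C(C)=C\[C@@H]1COC(C)(C)O1 | intermediate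
4 | (2Z)-3-[(4R)-2,2-dimethyl-1,3-dioxolan-4-yl]-N-methoxy-N,2-dimethylprop-2-enamide | CON(C)C(=O)/C(C)=C\[C@@H]1COC(C)(C)O1 | intermediate (not isolated)
5 | (3Z)-4-[(4R)-2,2-dimethyl-1,3-dioxolan-4-yl]-3-methylbut-3-en-2-one | CC(=O)/C(C)=C\[C@@H]1COC(C)(C)O1 | intermediate
6 | 2-methylenepropane-1,3-diol | C=C(CO)CO | starting material
7 | 2-{[(4-methoxybenzyl)oxy]methyl}prop-2-en-1-ol | C=C(CO)COCc1ccc(OC)cc1 | intermediate
8 | 2-{[(4-methoxybenzyl)oxy]methyl}prop-2-enal | C=C(C=O)COCc1ccc(OC)cc1 | intermediate
9 | enol diisopinocampheylborinate of 5 | C=C(OB([C@H]1C[C@H]2C[C@@H]([C@@H]1C)C2(C)C)[C@H]3C[C@H]4C[C@@H]([C@@H]3C)C4(C)C)/C(C)=C\[C@@H]5COC(C)(C)O5 | intermediate (not isolated)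
10 | (1Z,5S)-1-[(4R)-2,2-dimethyl-1,3-dioxolan-4-yl]-5-hydroxy-6-{[(4-methoxybenzyl)oxy]methyl}-2-methylhepta-1,6-dien-3-one | C=C(COCc1ccc(OC)cc1)[C@@H](O)CC(=O)/C(C)=C\[C@@H]2COC(C)(C)O2 | intermediate
11 | C1 triisopropylsilyl ether of 10, (1S,6R) | C=C(COCc1ccc(OC)cc1)[C@@H](O[Si](C(C)C)(C(C)C)C(C)C)CC(=O)/C(C)=C\[C@@H]2COC(C)(C)O2 | intermediate
12 | (1S,3S,6R) C3 allylic alcohol | C=C(COCc1ccc(OC)cc1)[C@@H](O[Si](C(C)C)(C(C)C)C(C)C)C[C@H](O)/C(C)=C\[C@@H]2COC(C)(C)O2 | intermediate
13 | (1S,3S,6R) C3 tert-butyldimethylsilyl ether | C=C(COCc1ccc(OC)cc1)[C@@H](O[Si](C(C)C)(C(C)C)C(C)C)C[C@H](O[Si](C)(C)C(C)(C)C)/C(C)=C\[C@@H]2COC(C)(C)O2 | intermediate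
14 | (1S,3S,6R) C6,C7-diol | C=C(COCc1ccc(OC)cc1)[C@@H](O[Si](C(C)C)(C(C)C)C(C)C)C[C@H](O[Si](C)(C)C(C)(C)C)/C(C)=C\[C@@H](O)CO | intermediate
15 | C6,C7-bis(triethylsilyl) ether | C=C(COCc1ccc(OC)cc1)[C@@H](O[Si](C(C)C)(C(C)C)C(C)C)C[C@H](O[Si](C)(C)C(C)(C)C)/C(C)=C\[C@@H](O[Si](CC)(CC)CC)CO[Si](CC)(CC)CC | intermediate
16 | (1S,3S,6R) C7 aldehyde, C6 triethylsilyl ether | C=C(COCc1ccc(OC)cc1)[C@@H](O[Si](C(C)C)(C(C)C)C(C)C)C[C@H](O[Si](C)(C)C(C)(C)C)/C(C)=C\[C@@H](O[Si](CC)(CC)CC)C=O | intermediate
17 | tert-butyl diazoacetate | CC(C)(C)OC(=O)C=[N+]=[N-] | starting material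
18 | tert-butyl β-keto ester, C9 OPMB | C=C(COCc1ccc(OC)cc1)[C@@H](O[Si](C(C)C)(C(C)C)C(C)C)C[C@H](O[Si](C)(C)C(C)(C)C)/C(C)=C\[C@@H](O[Si](CC)(CC)CC)C(=O)CC(=O)OC(C)(C)C | intermediate
19 | tert-butyl β-keto ester, C9 alcohol | C=C(CO)[C@@H](O[Si](C(C)C)(C(C)C)C(C)C)C[C@H](O[Si](C)(C)C(C)(C)C)/C(C)=C\[C@@H](O[Si](CC)(CC)CC)C(=O)CC(=O)OC(C)(C)C | intermediate
20 | acylketene from 19 | C=C(CO)[C@@H](O[Si](C(C)C)(C(C)C)C(C)C)C[C@H](O[Si](C)(C)C(C)(C)C)/C(C)=C\[C@@H](O[Si](CC)(CC)CC)C(=O)C=C=O | intermediate (not isolated)
21 | twelve-membered allyl β-keto lactone, (1S,3S,6R) | C=C1COC(=O)CC(=O)[C@H](O[Si](CC)(CC)CC)/C=C(/C)[C@@H](O[Si](C)(C)C(C)(C)C)C[C@@H]1O[Si](C(C)C)(C(C)C)C(C)C | intermediate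
22 | ten-membered C7 ketone with C10 methylene, (1S,3S,6R) | C=C1CCC(=O)[C@H](O[Si](CC)(CC)CC)/C=C(/C)[C@@H](O[Si](C)(C)C(C)(C)C)C[C@@H]1O[Si](C(C)C)(C(C)C)C(C)C | intermediate
23 | C6 α-hydroxy ketone | C=C1CCC(=O)[C@H](O)/C=C(/C)[C@@H](O[Si](C)(C)C(C)(C)C)C[C@@H]1O[Si](C(C)C)(C(C)C)C(C)C | intermediate
24 | ethyl 2-(diethoxyphosphoryl)prop-2-enoate | C=C(C(=O)OCC)P(=O)(OCC)OCC | starting material
25 | (4-methoxyphenyl)methanol | COc1ccc(CO)cc1 | starting material
26 | ethyl 2-(diethoxyphosphoryl)-3-[(4-methoxybenzyl)oxy]propanoate (racemic) | CCOC(=O)C(COCc1ccc(OC)cc1)P(=O)(OCC)OCC | intermediate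
27 | 2-(diethoxyphosphoryl)-3-[(4-methoxybenzyl)oxy]propanoic acid (racemic) | OC(=O)C(COCc1ccc(OC)cc1)P(=O)(OCC)OCC | intermediate
28 | C6 phosphonoester of 23 (C11 epimers) | C=C1CCC(=O)[C@H](OC(=O)C(COCc2ccc(OC)cc2)P(=O)(OCC)OCC)/C=C(/C)[C@@H](O[Si](C)(C)C(C)(C)C)C[C@@H]1O[Si](C(C)C)(C(C)C)C(C)C | intermediate
29 | butenolide, C13 OPMB, C3 OTBS, C1 OTIPS | C=C1CCC2=C(COCc3ccc(OC)cc3)C(=O)O[C@@H]2/C=C(/C)[C@@H](O[Si](C)(C)C(C)(C)C)C[C@@H]1O[Si](C(C)C)(C(C)C)C(C)C | intermediate
30 | butenolide, C13 alcohol | C=C1CCC2=C(CO)C(=O)O[C@@H]2/C=C(/C)[C@@H](O[Si](C)(C)C(C)(C)C)C[C@@H]1O[Si](C(C)C)(C(C)C)C(C)C | intermediate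
31 | butenolide, C3,C13-diol | C=C1CCC2=C(CO)C(=O)O[C@@H]2/C=C(/C)[C@@H](O)C[C@@H]1O[Si](C(C)C)(C(C)C)C(C)C | intermediate
32 | C3,C13-diacetate, C1 OTIPS | C=C1CCC2=C(COC(C)=O)C(=O)O[C@@H]2/C=C(/C)[C@@H](OC(C)=O)C[C@@H]1O[Si](C(C)C)(C(C)C)C(C)C | intermediate
33 | (1S,3S,6R) C1 alcohol diacetate | C=C1CCC2=C(COC(C)=O)C(=O)O[C@@H]2/C=C(/C)[C@@H](OC(C)=O)C[C@@H]1O | intermediate
34 | 2,3-dimethylbut-2-ene | CC(C)=C(C)C | starting material
35 | 2-methoxypropan-2-yl hydroperoxide | COC(C)(C)OO | intermediate
36 | (1S) C1 methanesulfonate | C=C1CCC2=C(COC(C)=O)C(=O)O[C@@H]2/C=C(/C)[C@@H](OC(C)=O)C[C@@H]1OS(C)(=O)=O | intermediate (not isolated)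
37 | (1R,3S,6R) C1 (2-methoxypropan-2-yl)peroxy diacetate | C=C1CCC2=C(COC(C)=O)C(=O)O[C@@H]2/C=C(/C)[C@@H](OC(C)=O)C[C@H]1OOC(C)(C)OC | intermediate
38 | CNP0174966.1, (1R,3S,6R)-3,13-diacetoxy-1-hydroperoxygermacra-4Z,7(11),10(14)-trien-12,6-olide | C=C1CCC2=C(COC(C)=O)C(=O)O[C@@H]2/C=C(/C)[C@@H](OC(C)=O)C[C@H]1OO | target

## Step count and least certain steps

Total step count: 27. Longest linear sequence: 22 steps (1 to 38 through steps 1, 2, 5–16, 19–24, 26 and 27).

**Step 15 (key step).** The most likely failure is intermolecular allylation, which leads to oligomers. The next is protonation of the enolate with loss of the allyl unit, if closure of the strained ten-membered ring is slower than proton transfer.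
Fallback (sets out from 19, returns at 22): 19 would be treated with methyl chloroformate and pyridine to give the C9 methyl carbonate F1. Under Pd(PPh3)4 with 1,2-bis(diphenylphosphino)ethane at high dilution, the stabilised enolate of the intact β-keto ester would attack the π-allyl unit in a Tsuji–Trost macrocyclisation and form the ten-membered ketone with the tert-butoxycarbonyl group still on C8, F2. Heating F2 in wet toluene would take it through the acylketene and the β-keto acid, with loss of CO2, to 22. Here the C8–C9 bond is made with a non-decarboxylated, more persistent nucleophile, and the carboxyl group is removed afterwards.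

**Step 26.** Three processes threaten it: attack at C14 with allylic transposition, ionisation of the allylic mesylate with loss of configuration or participation of the C3 acetate, and acyl transfer from an acetate to the peroxide anion.
Fallback (sets out from 33, returns at 38): a Mitsunobu reaction of 33 with 2-nitrobenzenesulfonylhydrazide (PPh3, diethyl azodicarboxylate, THF, −30 °C) would give the C1 sulfonylhydrazide F3. On warming it would lose the sulfinic acid to give the allylic diazene F4, and then dinitrogen by a retro-ene shift that places hydrogen on C14 and the alkene at C1=C10, giving the (1(10)E,4Z)-dienolide diacetate F5 (the same structure as A1). Dye-sensitised photooxygenation of F5 (O2, tetraphenylporphyrin, visible light, CH2Cl2, 0 °C) would then install the C1 hydroperoxide and the C10=C14 methylene in one Schenck ene reaction and give 38. The C1 configuration would then be set by the conformation of the ring rather than by inversion.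

**Step 20.** Loss of 4-methoxybenzyloxide from the phosphonate carbanion may outrun its addition to the hindered C7 ketone, and a stronger base would put C6 at risk of epimerisation.
Fallback (sets out from 22, returns at 29): ethyl 3-[(4-methoxybenzyl)oxy]propanoate F6 (from 25 and ethyl acrylate by base-catalysed oxa-Michael addition) would be converted into its lithium enolate (LiN(iPr)2, THF, −78 °C) and added to the C7 ketone of 22 to give the β-hydroxy ester F7. HF·pyridine would remove the triethylsilyl group, and the freed C6 hydroxyl would close the β-hydroxy γ-lactone F8. Thionyl chloride in pyridine would dehydrate F8 towards the acidic C11–H and give 29. This replaces the olefination by an intermolecular aldol addition of a preformed ester enolate, followed by lactonisation and elimination.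

**Step 12.** The α-silyloxy β,γ-unsaturated aldehyde may epimerise at C6 or move its alkene into conjugation before it is consumed, or carbon may migrate in place of hydride.
Fallback (sets out from 16, returns at 18): the lithium enolate of tert-butyl acetate (LiN(iPr)2, THF, −78 °C) would be added to 16 to give the C7 carbinol β-hydroxy ester F9 as a mixture of epimers. Dess–Martin periodinane (NaHCO3, CH2Cl2) would oxidise it to 18.

**Step 5.** Facial selectivity of the reagent-controlled methyl ketone aldol may be poor, and its sense rests on the stated assumption.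
Fallback (sets out from 5, returns at 10): 5 would be converted into its trimethylsilyl dienol ether F10 (Me3SiOTf, Et3N, CH2Cl2, 0 °C). F10 would be combined with 8 in a catalytic enantioselective Mukaiyama aldol reaction (SiCl4 activated by a chiral bisphosphoramide, iPr2NEt, CH2Cl2, −78 °C), the catalyst antipode being the one that gives the (1S) adduct 10 in the same configurational check.

## Further compounds

F1 | step 15 | C9 methyl carbonate of 19 | C=C(COC(=O)OC)[C@@H](O[Si](C(C)C)(C(C)C)C(C)C)C[C@H](O[Si](C)(C)C(C)(C)C)/C(C)=C\[C@@H](O[Si](CC)(CC)CC)C(=O)CC(=O)OC(C)(C)C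
F2 | step 15 | ten-membered C7 ketone with tert-butoxycarbonyl at C8 (C8 epimers) | C=C1CC(C(=O)OC(C)(C)C)C(=O)[C@H](O[Si](CC)(CC)CC)/C=C(/C)[C@@H](O[Si](C)(C)C(C)(C)C)C[C@@H]1O[Si](C(C)C)(C(C)C)C(C)C
F3 | step 26 | (1R) C1 N-(2-nitrobenzenesulfonyl)hydrazide of the diacetate | C=C1CCC2=C(COC(C)=O)C(=O)O[C@@H]2/C=C(/C)[C@@H](OC(C)=O)C[C@H]1N(N)S(=O)(=O)c3ccccc3[N+](=O)[O-]
F4 | step 26 | (1R) C1 allylic diazene | C=C1CCC2=C(COC(C)=O)C(=O)O[C@@H]2/C=C(/C)[C@@H](OC(C)=O)C[C@H]1N=N
F5 | step 26 | (1(10)E,4Z)-germacradienolide diacetate | C/C1=C\C[C@H](OC(C)=O)/C(C)=C\[C@H]2OC(=O)C(COC(C)=O)=C2CC1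
F6 | step 20 | ethyl 3-[(4-methoxybenzyl)oxy]propanoate | CCOC(=O)CCOCc1ccc(OC)cc1
F7 | step 20 | C7 tertiary alcohol β-hydroxy ester (C7 and C11 epimers) | C=C1CCC(O)(C(COCc2ccc(OC)cc2)C(=O)OCC)[C@H](O[Si](CC)(CC)CC)/C=C(/C)[C@@H](O[Si](C)(C)C(C)(C)C)C[C@@H]1O[Si](C(C)C)(C(C)C)C(C)C
F8 | step 20 | β-hydroxy γ-lactone (C7 and C11 epimers) | C=C1CCC2(O)C(COCc3ccc(OC)cc3)C(=O)O[C@@H]2/C=C(/C)[C@@H](O[Si](C)(C)C(C)(C)C)C[C@@H]1O[Si](C(C)C)(C(C)C)C(C)C
F9 | step 12 | C7 carbinol tert-butyl β-hydroxy ester (C7 epimers) | C=C(COCc1ccc(OC)cc1)[C@@H](O[Si](C(C)C)(C(C)C)C(C)C)C[C@H](O[Si](C)(C)C(C)(C)C)/C(C)=C\[C@@H](O[Si](CC)(CC)CC)C(O)CC(=O)OC(C)(C)C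
F10 | step 5 | trimethylsilyl dienol ether of 5 | C=C(O[Si](C)(C)C)/C(C)=C\[C@@H]1COC(C)(C)O1
A1 | alternative 1 | (1(10)E,4Z)-germacradienolide diacetate | C/C1=C\C[C@H](OC(C)=O)/C(C)=C\[C@H]2OC(=O)C(COC(C)=O)=C2CC1
A2 | alternative 1 | open-chain alkynyl Z-enal diacetate | O=C/C=C(/C)[C@@H](OC(C)=O)C/C=C(\C)CCC#CCOC(C)=O
A3 | alternative 2 | (1S)-silyloxy 3-acetoxy macrocyclic butenolide | C=C1CCC2=C(COC(C)=O)C(=O)O[C@@H]2/C=C(/C)[C@@H](OC(C)=O)C[C@@H]1O[Si](C)(C)C(C)(C)C
A4 | alternative 2 | ten-membered (3Z,5Z)-diene with exocyclic alkylidene carboxylic acid | C=C1CC/C(=C(\COC(C)=O)/C(O)=O)/C=C\C(C)=C/C[C@@H]1O[Si](C)(C)C(C)(C)C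
A5 | alternative 3 | ten-membered (1(10)Z,4Z)-dienyl triflate | FC(F)(F)S(=O)(=O)O/C1=C\C[C@H](OCOC)/C(C)=C\[C@@H](OCc2ccc(OC)cc2)C3(OCCO3)CC1
A6 | alternative 3 | cis-dialkenylcyclohexanol | C=C[C@]1(O)CCC2(OCCO2)[C@H](OCc3ccc(OC)cc3)[C@@H]1/C(C)=C/OCOC
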